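**Assumption:** L-valine, 5-methoxyresorcinol and 4-hydroxybenzaldehyde are taken as the commercial starting materials, and all other reagents named below are bought. The route is a paper design built on literature precedent for each reaction type; it has not been run.

## Retrosynthetic overview

1. The target comes from a 4'-O-pivaloyl 7-O-(1,1-dimethylallyl) isoflavone by aromatic Claisen rearrangement (C6 is blocked, so the prenyl group goes to C8) and final ester methanolysis.
2. The pyranone ring is formed last: a 2'-hydroxychalcone undergoes Tl(III) oxidative 1,2-aryl shift and acid ring closure; the A and B rings are bought as benzenes.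
3. The chalcone comes from a Claisen–Schmidt aldol condensation of a fully functionalised acetophenone with 4-(methoxymethoxy)benzaldehyde; this bond becomes C2–C3 of the isoflavone and joins the A- and B-ring fragments.
4. The acetophenone comes from 5-methoxyresorcinol bis-MOM ether by three successive directed ortho-lithiations: TMS block at the future C8, opening of (R)-isopropyloxirane, Weinreb acylation.
5. (R)-Isopropyloxirane comes from L-valine (chlorination with retention, reduction, ring closure with inversion); this is the source of the only stereocentre.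

## Route

Step 1
Reactants: 1 L-valine
Product: 2 (2S)-2-chloro-3-methylbutanoic acid
Conditions: NaNO2, 6 M HCl, 0 °C → rt
Reagents that add atoms: hydrochloric acid, Cl
Why: Diazotisation of the α-amino acid in HCl replaces NH2 by Cl with net retention (double inversion through carboxylate participation), so the (S) centre of L-valine is kept.

Step 2
Reactants: 2 (2S)-2-chloro-3-methylbutanoic acid
Product: 3 (2S)-2-chloro-3-methylbutan-1-ol
Conditions: LiAlH4, Et2O, 0 °C; aq. work-up
Reagents that add atoms: none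
Why: Hydride reduction of the carboxylic acid to the primary alcohol at 0 °C leaves the secondary C–Cl bond and its configuration untouched.

Step 3
Reactants: 3 (2S)-2-chloro-3-methylbutan-1-ol
Product: 4 (2R)-2-(propan-2-yl)oxirane
Conditions: KOH, H2O, 0 °C → 40 °C, distil product
Reagents that add atoms: none
Why: Intramolecular Williamson (SN2) ring closure, in which the alkoxide displaces chloride with clean inversion, gives the (R)-epoxide.

Step 4
Reactants: 5 5-methoxybenzene-1,3-diol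
Product: 6 1-methoxy-3,5-bis(methoxymethoxy)benzene
Conditions: NaH, MOMCl, DMF, 0 °C → rt
Reagents that add atoms: chloromethyl methyl ether, COCCl
Why: Williamson O-alkylation of both phenoxides installs two MOM ethers that later serve as strong directing groups for ortho-lithiation.

Step 5
Reactants: 6 1-methoxy-3,5-bis(methoxymethoxy)benzene
Product: 8 [4-methoxy-2,6-bis(methoxymethoxy)phenyl]trimethylsilane, via aryllithium 7 (not isolated)
Conditions: n-BuLi, THF, 0 °C; TMSCl, −78 °C → rt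
Reagents that add atoms: chlorotrimethylsilane, C[Si](C)(C)Cl
Why: Directed ortho-metalation occurs at the C–H flanked by the two chelating OMOM groups, and the silyl quench blocks this position (the future C8).

Step 6
Reactants: 8 [4-methoxy-2,6-bis(methoxymethoxy)phenyl]trimethylsilane; 4 (2R)-2-(propan-2-yl)oxirane
Product: 10 (2S)-1-[6-methoxy-2,4-bis(methoxymethoxy)-3-(trimethylsilyl)phenyl]-3-methylbutan-2-ol, via aryllithium 9 (not isolated)
Conditions: n-BuLi, THF, 0 °C; then 4, BF3·OEt2, −78 °C; pH 7 aqueous quench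
Reagents that add atoms: none
Why: The second directed ortho-metalation can only take place at the two equivalent sites between OMe and OMOM, and BF3-promoted SN2 opening of the epoxide at its CH2 terminus leaves the carbinol centre untouched (the R epoxide gives the S alcohol only because the CIP priorities change).

Step 7
Reactants: 10 (2S)-1-[6-methoxy-2,4-bis(methoxymethoxy)-3-(trimethylsilyl)phenyl]-3-methylbutan-2-ol
Product: 11 tert-butyl({(2S)-1-[6-methoxy-2,4-bis(methoxymethoxy)-3-(trimethylsilyl)phenyl]-3-methylbutan-2-yl}oxy)dimethylsilane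
Conditions: TBSCl, imidazole, DMF, 40 °C
Reagents that add atoms: tert-butyldimethylsilyl chloride, CC(C)(C)[Si](C)(C)Cl
Why: Silyl ether formation removes the acidic OH before the third lithiation and does not touch the stereocentre.

Step 8
Reactants: 11 tert-butyl({(2S)-1-[6-methoxy-2,4-bis(methoxymethoxy)-3-(trimethylsilyl)phenyl]-3-methylbutan-2-yl}oxy)dimethylsilane
Product: 14 1-{3-[(2S)-2-{[tert-butyl(dimethyl)silyl]oxy}-3-methylbutyl]-2-methoxy-4,6-bis(methoxymethoxy)-5-(trimethylsilyl)phenyl}ethan-1-one, via aryllithium 12 (not isolated), via lithium hemiaminal 13 (not isolated)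
Conditions: s-BuLi, TMEDA, THF, −78 °C; MeC(O)N(OMe)Me, −78 → 0 °C; H2O
Reagents that add atoms: N-methoxy-N-methylacetamide, CC(=O)N(C)OC
Why: Directed ortho-metalation at the last ring C–H (between OMe and OMOM) followed by Weinreb amide acylation stops at the methyl ketone because the chelated tetrahedral adduct only collapses on work-up.

Step 9
Reactants: 14 1-{3-[(2S)-2-{[tert-butyl(dimethyl)silyl]oxy}-3-methylbutyl]-2-methoxy-4,6-bis(methoxymethoxy)-5-(trimethylsilyl)phenyl}ethan-1-one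
Product: 15 1-{4,6-dihydroxy-3-[(2S)-2-hydroxy-3-methylbutyl]-2-methoxyphenyl}ethan-1-one
Conditions: 3 M HCl in MeOH, 50 °C
Reagents that add atoms: none
Why: Acid methanolysis cleaves both MOM acetals and the TBS ether, and the aryl–Si bond at the carbon flanked by two phenols undergoes ipso-protodesilylation under the same conditions.

Step 10
Reactants: 15 1-{4,6-dihydroxy-3-[(2S)-2-hydroxy-3-methylbutyl]-2-methoxyphenyl}ethan-1-one
Product: 16 1-{4-(benzyloxy)-6-hydroxy-3-[(2S)-2-hydroxy-3-methylbutyl]-2-methoxyphenyl}ethan-1-one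
Conditions: BnBr (1.05 equiv), K2CO3, acetone, reflux
Reagents that add atoms: benzyl bromide, BrCc1ccccc1
Why: Selective Williamson etherification of the non-chelated 4-OH works because the 6-OH is hydrogen-bonded to the ketone and the aliphatic OH is not deprotonated by K2CO3.

Step 11
Reactants: 17 4-hydroxybenzaldehyde
Product: 18 4-(methoxymethoxy)benzaldehyde
Conditions: MOMCl, i-Pr2NEt, CH2Cl2, 0 °C → rt
Reagents that add atoms: chloromethyl methyl ether, COCCl
Why: MOM protection of the phenol gives an electron-rich, base-stable B-ring aldehyde whose aryl group migrates readily in the later oxidative rearrangement.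

Step 12
Reactants: 16 1-{4-(benzyloxy)-6-hydroxy-3-[(2S)-2-hydroxy-3-methylbutyl]-2-methoxyphenyl}ethan-1-one; 18 4-(methoxymethoxy)benzaldehyde
Product: 20 (2E)-1-{4-(benzyloxy)-6-hydroxy-3-[(2S)-2-hydroxy-3-methylbutyl]-2-methoxyphenyl}-3-[4-(methoxymethoxy)phenyl]prop-2-en-1-one, via aldol adduct 19 (not isolated)
Conditions: 50% aq. KOH, EtOH, rt, 24–48 h
Reagents that add atoms: none
Why: Claisen–Schmidt aldol condensation of the methyl ketone enolate with the non-enolisable aldehyde, followed by E1cB dehydration, gives the (E)-chalcone and forms the bond that becomes C2–C3 of the isoflavone.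

Step 13
Reactants: 20 (2E)-1-{4-(benzyloxy)-6-hydroxy-3-[(2S)-2-hydroxy-3-methylbutyl]-2-methoxyphenyl}-3-[4-(methoxymethoxy)phenyl]prop-2-en-1-one
Product: 21 1-{4-(benzyloxy)-6-hydroxy-3-[(2S)-2-hydroxy-3-methylbutyl]-2-methoxyphenyl}-3,3-dimethoxy-2-[4-(methoxymethoxy)phenyl]propan-1-one
Conditions: Tl(NO3)3·3H2O (1.1 equiv), MeOH/HC(OMe)3, rt, 1–3 h
Reagents that add atoms: methanol, CO
Why: Thallium(III)-mediated oxidative rearrangement (methoxythallation of the enone, then 1,2-shift of the electron-rich aryl group from Cβ to Cα with loss of Tl(I)) gives the 2-aryl-3,3-dimethoxy ketone, whose new α-centre is lost in the next step.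

Step 14
Reactants: 21 1-{4-(benzyloxy)-6-hydroxy-3-[(2S)-2-hydroxy-3-methylbutyl]-2-methoxyphenyl}-3,3-dimethoxy-2-[4-(methoxymethoxy)phenyl]propan-1-one
Product: 22 7-(benzyloxy)-3-(4-hydroxyphenyl)-6-[(2S)-2-hydroxy-3-methylbutyl]-5-methoxy-4H-chromen-4-one
Conditions: 10% HCl in MeOH, reflux
Reagents that add atoms: none
Why: Acid-catalysed cyclisation of the only free ortho-phenol onto the acetal and loss of methanol closes the pyranone ring, while the same conditions cleave the MOM ether and leave the benzyl ether intact.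

Step 15
Reactants: 22 7-(benzyloxy)-3-(4-hydroxyphenyl)-6-[(2S)-2-hydroxy-3-methylbutyl]-5-methoxy-4H-chromen-4-one
Product: 23 4-{7-(benzyloxy)-6-[(2S)-2-hydroxy-3-methylbutyl]-5-methoxy-4-oxo-4H-chromen-3-yl}phenyl 2,2-dimethylpropanoate
Conditions: PivCl (1.1 equiv), Et3N, CH2Cl2, 0 °C
Reagents that add atoms: pivaloyl chloride, CC(C)(C)C(=O)Cl
Why: Selective O-acylation of the phenol over the hindered secondary alcohol (no DMAP) gives a pivalate that survives hydrogenolysis, DBU and heat and is later removed without acid.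

Step 16
Reactants: 23 4-{7-(benzyloxy)-6-[(2S)-2-hydroxy-3-methylbutyl]-5-methoxy-4-oxo-4H-chromen-3-yl}phenyl 2,2-dimethylpropanoate
Product: 24 4-{7-hydroxy-6-[(2S)-2-hydroxy-3-methylbutyl]-5-methoxy-4-oxo-4H-chromen-3-yl}phenyl 2,2-dimethylpropanoate
Conditions: H2 (1 atm), 10% Pd/C, EtOAc, rt, monitored
Reagents that add atoms: none
Why: Catalytic hydrogenolysis of the benzyl ether frees the 7-OH alone, since O-benzyl cleavage is much faster than reduction of the chromone double bond.

Step 17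
Reactants: 24 4-{7-hydroxy-6-[(2S)-2-hydroxy-3-methylbutyl]-5-methoxy-4-oxo-4H-chromen-3-yl}phenyl 2,2-dimethylpropanoate
Product: 25 4-{6-[(2S)-2-hydroxy-3-methylbutyl]-5-methoxy-7-[(2-methylbut-3-yn-2-yl)oxy]-4-oxo-4H-chromen-3-yl}phenyl 2,2-dimethylpropanoate
Conditions: 3-chloro-3-methylbut-1-yne, DBU, CuCl2·2H2O (1 mol%), MeCN, 0 °C → rt
Reagents that add atoms: 3-chloro-3-methylbut-1-yne, C#CC(C)(C)Cl
Why: Copper-catalysed propargylic etherification (through a copper allenylidene) alkylates the acidic 7-phenol with the tertiary propargyl chloride, and the aliphatic alcohol is not deprotonated by DBU.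

Step 18
Reactants: 25 4-{6-[(2S)-2-hydroxy-3-methylbutyl]-5-methoxy-7-[(2-methylbut-3-yn-2-yl)oxy]-4-oxo-4H-chromen-3-yl}phenyl 2,2-dimethylpropanoate
Product: 26 4-{6-[(2S)-2-hydroxy-3-methylbutyl]-5-methoxy-7-[(2-methylbut-3-en-2-yl)oxy]-4-oxo-4H-chromen-3-yl}phenyl 2,2-dimethylpropanoate
Conditions: H2 (1 atm), Lindlar catalyst, quinoline, EtOAc, rt
Reagents that add atoms: none
Why: Lindlar semi-hydrogenation stops at the terminal alkene and does not reduce the chromone or the ester.

Step 19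
Reactants: 26 4-{6-[(2S)-2-hydroxy-3-methylbutyl]-5-methoxy-7-[(2-methylbut-3-en-2-yl)oxy]-4-oxo-4H-chromen-3-yl}phenyl 2,2-dimethylpropanoate
Product: 28 4-{7-hydroxy-6-[(2S)-2-hydroxy-3-methylbutyl]-5-methoxy-8-(3-methylbut-2-en-1-yl)-4-oxo-4H-chromen-3-yl}phenyl 2,2-dimethylpropanoate, via ortho-dienone 27 (not isolated)
Conditions: PhNEt2, 130 °C
Reagents that add atoms: none
Why: Aromatic Claisen [3,3]-sigmatropic rearrangement of the 1,1-dimethylallyl ether delivers a linear prenyl group to the only free ortho position (C8, since C6 is substituted), followed by tautomerisation to the phenol.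

Step 20
Reactants: 28 4-{7-hydroxy-6-[(2S)-2-hydroxy-3-methylbutyl]-5-methoxy-8-(3-methylbut-2-en-1-yl)-4-oxo-4H-chromen-3-yl}phenyl 2,2-dimethylpropanoate
Product: 29 7-hydroxy-3-(4-hydroxyphenyl)-6-[(2S)-2-hydroxy-3-methylbutyl]-5-methoxy-8-(3-methylbut-2-en-1-yl)-4H-chromen-4-one
Conditions: K2CO3, MeOH, rt; aq. NH4Cl work-up
Reagents that add atoms: none
Why: Base-catalysed methanolysis (transesterification) of the aryl pivalate frees the 4'-phenol without acid, so the ortho-prenyl phenol does not cyclise to a chroman.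

## Compound list

1 | L-valine | CC(C)[C@H](N)C(=O)O | starting material
2 | (2S)-2-chloro-3-methylbutanoic acid | CC(C)[C@H](Cl)C(=O)O | intermediate
3 | (2S)-2-chloro-3-methylbutan-1-ol | CC(C)[C@H](Cl)CO | intermediate
4 | (2R)-2-(propan-2-yl)oxirane | CC(C)[C@@H]1CO1 | intermediate
5 | 5-methoxybenzene-1,3-diol (5-methoxyresorcinol) | COc1cc(O)cc(O)c1 | starting material
6 | 1-methoxy-3,5-bis(methoxymethoxy)benzene | COCOc1cc(OC)cc(OCOC)c1 | intermediate
7 | [4-methoxy-2,6-bis(methoxymethoxy)phenyl]lithium (not isolated) | [Li]c1c(OCOC)cc(OC)cc1OCOC | intermediate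
8 | [4-methoxy-2,6-bis(methoxymethoxy)phenyl]trimethylsilane | C[Si](C)(C)c1c(OCOC)cc(OC)cc1OCOC | intermediate
9 | [6-methoxy-2,4-bis(methoxymethoxy)-3-(trimethylsilyl)phenyl]lithium (not isolated) | [Li]c1c(OC)cc(OCOC)c([Si](C)(C)C)c1OCOC | intermediate
10 | (2S)-1-[6-methoxy-2,4-bis(methoxymethoxy)-3-(trimethylsilyl)phenyl]-3-methylbutan-2-ol | COc1cc(OCOC)c([Si](C)(C)C)c(OCOC)c1C[C@H](O)C(C)C | intermediate
11 | tert-butyl({(2S)-1-[6-methoxy-2,4-bis(methoxymethoxy)-3-(trimethylsilyl)phenyl]-3-methylbutan-2-yl}oxy)dimethylsilane | COc1cc(OCOC)c([Si](C)(C)C)c(OCOC)c1C[C@H](O[Si](C)(C)C(C)(C)C)C(C)C | intermediate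
12 | {3-[(2S)-2-{[tert-butyl(dimethyl)silyl]oxy}-3-methylbutyl]-2-methoxy-4,6-bis(methoxymethoxy)-5-(trimethylsilyl)phenyl}lithium (not isolated) | [Li]c1c(OC)c(C[C@H](O[Si](C)(C)C(C)(C)C)C(C)C)c(OCOC)c([Si](C)(C)C)c1OCOC | intermediate
13 | lithium 1-aryl-1-[methoxy(methyl)amino]ethan-1-olate, the tetrahedral Weinreb adduct of 12 (not isolated; new centre undefined) | CC(O[Li])(N(C)OC)c1c(OC)c(C[C@H](O[Si](C)(C)C(C)(C)C)C(C)C)c(OCOC)c([Si](C)(C)C)c1OCOC | intermediate
14 | 1-{3-[(2S)-2-{[tert-butyl(dimethyl)silyl]oxy}-3-methylbutyl]-2-methoxy-4,6-bis(methoxymethoxy)-5-(trimethylsilyl)phenyl}ethan-1-one | CC(=O)c1c(OC)c(C[C@H](O[Si](C)(C)C(C)(C)C)C(C)C)c(OCOC)c([Si](C)(C)C)c1OCOC | intermediate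
15 | 1-{4,6-dihydroxy-3-[(2S)-2-hydroxy-3-methylbutyl]-2-methoxyphenyl}ethan-1-one | CC(=O)c1c(OC)c(C[C@H](O)C(C)C)c(O)cc1O | intermediate
16 | 1-{4-(benzyloxy)-6-hydroxy-3-[(2S)-2-hydroxy-3-methylbutyl]-2-methoxyphenyl}ethan-1-one | CC(=O)c1c(OC)c(C[C@H](O)C(C)C)c(OCc2ccccc2)cc1O | intermediate
17 | 4-hydroxybenzaldehyde | O=Cc1ccc(O)cc1 | starting material
18 | 4-(methoxymethoxy)benzaldehyde | COCOc1ccc(C=O)cc1 | intermediate
19 | 1-{4-(benzyloxy)-6-hydroxy-3-[(2S)-2-hydroxy-3-methylbutyl]-2-methoxyphenyl}-3-hydroxy-3-[4-(methoxymethoxy)phenyl]propan-1-one (not isolated; carbinol epimers) | COCOc1ccc(cc1)C(O)CC(=O)c1c(OC)c(C[C@H](O)C(C)C)c(OCc2ccccc2)cc1O | intermediate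
20 | (2E)-1-{4-(benzyloxy)-6-hydroxy-3-[(2S)-2-hydroxy-3-methylbutyl]-2-methoxyphenyl}-3-[4-(methoxymethoxy)phenyl]prop-2-en-1-one | COCOc1ccc(/C=C/C(=O)c2c(OC)c(C[C@H](O)C(C)C)c(OCc3ccccc3)cc2O)cc1 | intermediate
21 | 1-{4-(benzyloxy)-6-hydroxy-3-[(2S)-2-hydroxy-3-methylbutyl]-2-methoxyphenyl}-3,3-dimethoxy-2-[4-(methoxymethoxy)phenyl]propan-1-one (C2 epimers) | COCOc1ccc(cc1)C(C(OC)OC)C(=O)c1c(OC)c(C[C@H](O)C(C)C)c(OCc2ccccc2)cc1O | intermediate
22 | 7-(benzyloxy)-3-(4-hydroxyphenyl)-6-[(2S)-2-hydroxy-3-methylbutyl]-5-methoxy-4H-chromen-4-one | COc1c(C[C@H](O)C(C)C)c(OCc2ccccc2)cc2occ(-c3ccc(O)cc3)c(=O)c12 | intermediate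
23 | 4-{7-(benzyloxy)-6-[(2S)-2-hydroxy-3-methylbutyl]-5-methoxy-4-oxo-4H-chromen-3-yl}phenyl 2,2-dimethylpropanoate | COc1c(C[C@H](O)C(C)C)c(OCc2ccccc2)cc2occ(-c3ccc(OC(=O)C(C)(C)C)cc3)c(=O)c12 | intermediate
24 | 4-{7-hydroxy-6-[(2S)-2-hydroxy-3-methylbutyl]-5-methoxy-4-oxo-4H-chromen-3-yl}phenyl 2,2-dimethylpropanoate | COc1c(C[C@H](O)C(C)C)c(O)cc2occ(-c3ccc(OC(=O)C(C)(C)C)cc3)c(=O)c12 | intermediate
25 | 4-{6-[(2S)-2-hydroxy-3-methylbutyl]-5-methoxy-7-[(2-methylbut-3-yn-2-yl)oxy]-4-oxo-4H-chromen-3-yl}phenyl 2,2-dimethylpropanoate | COc1c(C[C@H](O)C(C)C)c(OC(C)(C)C#C)cc2occ(-c3ccc(OC(=O)C(C)(C)C)cc3)c(=O)c12 | intermediate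
26 | 4-{6-[(2S)-2-hydroxy-3-methylbutyl]-5-methoxy-7-[(2-methylbut-3-en-2-yl)oxy]-4-oxo-4H-chromen-3-yl}phenyl 2,2-dimethylpropanoate | COc1c(C[C@H](O)C(C)C)c(OC(C)(C)C=C)cc2occ(-c3ccc(OC(=O)C(C)(C)C)cc3)c(=O)c12 | intermediate
27 | 4-{6-[(2S)-2-hydroxy-3-methylbutyl]-5-methoxy-8-(3-methylbut-2-en-1-yl)-4,7-dioxo-7,8-dihydro-4H-chromen-3-yl}phenyl 2,2-dimethylpropanoate (not isolated; C8 epimers) | COC1=C(C[C@H](O)C(C)C)C(=O)C(CC=C(C)C)C2=C1C(=O)C(c3ccc(OC(=O)C(C)(C)C)cc3)=CO2 | intermediate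
28 | 4-{7-hydroxy-6-[(2S)-2-hydroxy-3-methylbutyl]-5-methoxy-8-(3-methylbut-2-en-1-yl)-4-oxo-4H-chromen-3-yl}phenyl 2,2-dimethylpropanoate | COc1c(C[C@H](O)C(C)C)c(O)c(CC=C(C)C)c2occ(-c3ccc(OC(=O)C(C)(C)C)cc3)c(=O)c12 | intermediate
29 | 7-hydroxy-3-(4-hydroxyphenyl)-6-[(2S)-2-hydroxy-3-methylbutyl]-5-methoxy-8-(3-methylbut-2-en-1-yl)-4H-chromen-4-one | COc1c(C[C@H](O)C(C)C)c(O)c(CC=C(C)C)c2occ(-c3ccc(O)cc3)c(=O)c12 | target

## Summary

Total step count: 20.
Longest linear sequence: 17 steps (steps 1–3, 6–10, 12–20, from L-valine).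

Three steps most likely to fail:

**Step 8 (third lithiation and Weinreb acylation).** The aryllithium sits on a pentasubstituted ring and may enolise the amide instead of adding to it. The fallback sets out from 11, lithiated as before to 12. Aryllithium 12 is quenched with acetaldehyde, a small electrophile that adds rapidly, to give the benzylic carbinol 1-{3-[(2S)-2-{[tert-butyl(dimethyl)silyl]oxy}-3-methylbutyl]-2-methoxy-4,6-bis(methoxymethoxy)-5-(trimethylsilyl)phenyl}ethan-1-ol F1. F1 is then oxidised with Dess–Martin periodinane buffered with NaHCO3 in CH2Cl2, and the route is rejoined at 14.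

**Step 13 (thallium(III) oxidative rearrangement).** Early loss of the MOM group, aurone formation or oxidation of the electron-rich phenol could erode the yield. The fallback sets out from chalcone 20. NaOAc in refluxing EtOH closes it by oxa-Michael addition to the flavanone 7-(benzyloxy)-6-[(2S)-2-hydroxy-3-methylbutyl]-5-methoxy-2-[4-(methoxymethoxy)phenyl]-2,3-dihydro-4H-chromen-4-one F2. Koser's reagent PhI(OH)OTs in MeOH/HC(OMe)3 then brings about the oxidative 2,3-aryl shift to 7-(benzyloxy)-6-[(2S)-2-hydroxy-3-methylbutyl]-5-methoxy-3-[4-(methoxymethoxy)phenyl]-4H-chromen-4-one F3. Treating F3 with HCl in MeOH under the conditions of step 14 removes the MOM group, and the route is rejoined at 22.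

**Step 17 (tertiary propargyl ether on the hindered 7-OH).** The phenol is flanked by the C6 side chain, and the chloride may eliminate instead of etherifying. The fallback sets out from 24. O-Alkylation with prenyl bromide and K2CO3 in acetone (a primary allylic halide, much less demanding) gives 4-{6-[(2S)-2-hydroxy-3-methylbutyl]-5-methoxy-7-[(3-methylbut-2-en-1-yl)oxy]-4-oxo-4H-chromen-3-yl}phenyl 2,2-dimethylpropanoate F4. Montmorillonite K10 in CH2Cl2 at 0 °C then effects the [1,3] O-to-C prenyl shift to the only free ortho position, and the route is rejoined at 28, bypassing 25–27.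

## Further compounds

F1 | step 8 | 1-{3-[(2S)-2-{[tert-butyl(dimethyl)silyl]oxy}-3-methylbutyl]-2-methoxy-4,6-bis(methoxymethoxy)-5-(trimethylsilyl)phenyl}ethan-1-ol | CC(O)c1c(OC)c(C[C@H](O[Si](C)(C)C(C)(C)C)C(C)C)c(OCOC)c([Si](C)(C)C)c1OCOC
F2 | step 13 | 7-(benzyloxy)-6-[(2S)-2-hydroxy-3-methylbutyl]-5-methoxy-2-[4-(methoxymethoxy)phenyl]-2,3-dihydro-4H-chromen-4-one | COCOc1ccc(cc1)C1CC(=O)c2c(OC)c(C[C@H](O)C(C)C)c(OCc3ccccc3)cc2O1
F3 | step 13 | 7-(benzyloxy)-6-[(2S)-2-hydroxy-3-methylbutyl]-5-methoxy-3-[4-(methoxymethoxy)phenyl]-4H-chromen-4-one | COCOc1ccc(cc1)-c1coc2cc(OCc3ccccc3)c(C[C@H](O)C(C)C)c(OC)c2c1=O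
F4 | step 17 | 4-{6-[(2S)-2-hydroxy-3-methylbutyl]-5-methoxy-7-[(3-methylbut-2-en-1-yl)oxy]-4-oxo-4H-chromen-3-yl}phenyl 2,2-dimethylpropanoate | COc1c(C[C@H](O)C(C)C)c(OCC=C(C)C)cc2occ(-c3ccc(OC(=O)C(C)(C)C)cc3)c(=O)c12
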